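The data stem from a simulated flask on assumed constants, and the scatter is random.

**Our clock.** We decide to time this row by the product of [starting material] and hours, not by hours. The loading stands at 10 mol% in each flask, so if the steps that make and consume target both run through catalyst, a flask at lower [starting material] should simply run slower in proportion. That is the bench rule: at the same loading and equivalents, same product, same flask.

| flask | starting material | second substrate | free catalyst | remark | time |
|---|---|---|---|---|---|
| larch | 1.5 mM | 0.50 equiv | 10 mol% | run made earlier |  |
| oak | 31 mM | 0.50 equiv | 10 mol% | run made earlier |  |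
| dusk | 1.2 mM | 0.500 equiv | 10 mol% |  | 20 h |
| midnight | 2.5 mM | 0.500 equiv | 10 mol% |  | 20 h |
| autumn | 5.0 mM | 0.500 equiv | 10 mol% |  | 20 h |
| dawn | 10 mM | 0.500 equiv | 10 mol% |  | 20 h |
| summer | 20 mM | 0.500 equiv | 10 mol% |  | 20 h |

| run | time / h | target / % |
|---|---|---|
| larch | 0.833 | 10.1 |
| larch | 1.33 | 11.4 |
| larch | 2.00 | 17.4 |
| larch | 3.00 | 24.1 |
| larch | 4.00 | 27.7 |
| larch | 6.00 | 35.6 |
| larch | 10.0 | 34.9 |
| oak | 1.33 | 30.5 |
| oak | 3.00 | 11.4 |
| oak | 4.00 | 5.0 |
| oak | 6.00 | 0 |
| oak | 8.00 | 0.7 |
| oak | 10.0 | 0 |

(readings scatter by 1 percentage point)

- "hardly changes" means that all values lie within two and a half points (for a concentration: within two and a half percent of the largest)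

- amount of target at the end, in percent of the starting material charged for dusk, midnight, autumn, dawn, summer, in this order
- the shape of the row from first to last (rises, then falls / hardly changes / rises all the way / falls all the way / falls, then rises)

**Oak's tail.** Target in oak fell from 30.5% at 1.33 h to 5.0% at 4.00 h. We read this as a pseudo-first-order decay with constant 0.677 h⁻¹, so target in oak halves in 1.02 h. We call this reading the tail half-life. By the bench rule, a flask passes through a number of halvings equal to its [starting material] times its hours, divided by oak's [starting material] times the tail half-life.

**The border.** Oak's first reading stands at 1.30 halvings, and the tail is read from there on. Larch's last reading, at 10.0 h, stands at 0.473 and still shows 34.9%. Dusk reaches 0.756 halvings, fewer than oak's first reading, so it lies before the stretch on which the tail was read, and we expect it somewhat under larch's value. Counting on from oak's first reading, our own reckoning gives midnight 25.2%, autumn 8.45% and dawn 0.950%.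

**The forecast.** The forecast gives 34%, 21%, 8%, 1% and 0%, so the row falls all the way; its midnight value sits under ours, and it adds: “The order of the loss is the main uncertainty.”

**The flasks.** They give 28.7%, 14.7%, 4.37%, 0.406% and 0%, and the row falls all the way.

    starting material + free catalyst ⇌ catalyst intermediate A (K = 228 M⁻¹, k = 23.4 M⁻¹ min⁻¹)
    catalyst intermediate A → free catalyst + target (k = 0.192 min⁻¹)
    second substrate + free catalyst ⇌ catalyst intermediate B (K = 4100 M⁻¹, k = 5.84 M⁻¹ min⁻¹)
    catalyst intermediate B → free catalyst + second product (k = 0.187 min⁻¹)
    free catalyst + target → free catalyst + over-reaction product (k = 14.1 M⁻¹ min⁻¹)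
    free catalyst + target → spent catalyst (k = 1.14 M⁻¹ min⁻¹)
    2 starting material → self-condensation product (k = 0.0992 M⁻¹ min⁻¹)

**The check.** Midnight's 14.7% stands below our 25.2%, so the level from oak does not carry over. From midnight to autumn the tail half-life predicts a drop by a factor 2.98, and the flasks show 3.36. From autumn to dawn it predicts 8.89, and the flasks show 10.8. The loss to watch is the step from free catalyst + target to free catalyst + over-reaction product: in the summer run without that step, target stands at 71.2% instead of 0%.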